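The product readings were what I had, and I wanted them as a count rather than as a concentration.

| flask | starting material | free catalyst | product | time |
|---|---|---|---|---|
| larch | 0.0800 M | 1.60 × 10⁻⁴ M |  |  |
| ash | 0.120 M | 1.60 × 10⁻⁴ M |  |  |
| oak | 0.0800 M | 8.00 × 10⁻⁵ M |  |  |
| alder | 0.0800 M | 1.60 × 10⁻⁴ M | 0.0240 M |  |
| birch | 0.0400 M | 5.30 × 10⁻⁵ M |  | 47 min |

- larch run (time / min: [product] / M): 1.9: 0.0071; 4.2: 0.0147; 9.4: 0.0282; 21: 0.0367; 47: 0.0429
- ash run (time / min: [product] / M): 1.9: 0.0098; 4.2: 0.0234; 9.4: 0.0424; 21: 0.0539; 47: 0.0639
- oak run (time / min: [product] / M): 1.9: 0.0069; 4.2: 0.0104; 9.4: 0.0189; 21: 0.0286; 47: 0.0338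
- alder run (time / min: [product] / M): 1.9: 0.0329; 4.2: 0.0420; 9.4: 0.0507; 21: 0.0629; 47: 0.0654

(readings scatter by 0.001 M)

- the exponent of [starting material] in the starting rate at the charge of the larch run (at the point where two percent of the starting material have become product) (one fixed amount of product, the same in the runs compared)
- the exponent of [free catalyst] in the starting rate at the charge of the larch run (at the point where two percent of the starting material have become product)
- product in the birch run at 47 min, as a share of the starting material charged

- Overall: starting material -> product, with free catalyst as catalyst.
- Constant volume, constant temperature.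
- An order is taken over about fifteen percent of the charge, up and down.

For each reading I took the lifetime count: the logarithm of the charge over the charge minus the product made. It says how many first-order lifetimes would give that share, and nothing about what became of the rest.

The larch run counted 0.435 at 9.4 min and 0.768 at 47 min, so time grew 5.00 times and the count 1.77 times. The larch flask was plainly slowing.

The ash run, with 1.50 times the charge, counted 0.436 and 0.760 at those times. That is pseudo-first-order behaviour at this catalyst charge, since the count ignored the charge.

The alder run, counted on its gain over the added 0.0240 M, reached 0.729 at 47 min, against a scatter near 0.0270 on the larch count, so I set added product aside.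

The oak run, with less catalyst, counted 0.270 and 0.549. Oak against larch at 47 min gave 0.485 for the reach exponent, the power of the catalyst charge that carries the count at a fixed time from one flask to another. At 9.4 min the same reading gave 0.689, so the exponent fell with time.

The birch flask is asked at 47 min, so I used the late exponent. Its catalyst is a third of larch's, which gave a count of 0.450 and a share of 36.2 %.

The forecast gave exponents of 1 and 0.6 and 34 % for birch, below mine by 2.2 percentage points, and spoke of “a catalyst partly held as an inactive dimer”.

The birch flask gave 35.5 %, with exponents of 1.0 in starting material and 0.61 in catalyst at the start.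

    2 free catalyst ⇌ catalyst dimer, settled at all times (22100 L mol⁻¹)
    free catalyst + starting material → product + free catalyst (1206 L mol⁻¹ min⁻¹)
    starting material → decomposed substrate (0.02964 min⁻¹)
    2 free catalyst → 2 spent catalyst (2280 L mol⁻¹ min⁻¹)

Birch's count was 0.438, which against larch's 0.768 is a reach exponent of 0.509, below the starting exponent. Put on the oak run at its start, the reach exponent 0.485 gives a rate 0.715 of larch's, above the ratio found at equal product, which was 0.65.

(Readings and results were computed on assumed constants, noise included.)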